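(The runs stem from a simulated flask from invented constants, noise included.)

The vessel is closed and stirred, and I count its product as a share of the starting material charged. The zeta flask repeats the epsilon charge, 0.0800 M starting material and 0.0880 M coupling partner. Starting material is charged in less than coupling partner, so by the charge it is the limiting reagent.

| flask | starting material | coupling partner | time |
|---|---|---|---|
| epsilon | 0.0800 M | 0.0880 M |  |
| eta | 0.0480 M | 0.0560 M |  |
| delta | 0.0800 M | 0.0440 M |  |
| theta | 0.160 M | 0.0880 M |  |
| zeta | 0.0800 M | 0.0880 M | 90 min |

- epsilon run (time / min: [product] / M): 6.0: 0.0141; 12: 0.0216; 18: 0.0254; 24: 0.0294; 30: 0.0287; 36: 0.0300
- eta run (time / min: [product] / M): 6.0: 0.0078; 12: 0.0111; 18: 0.0140; 24: 0.0147; 30: 0.0159; 36: 0.0165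
- delta run (time / min: [product] / M): 6.0: 0.0104; 12: 0.0152; 18: 0.0181; 24: 0.0192; 30: 0.0213; 36: 0.0223
- theta run (time / min: [product] / M): 6.0: 0.0208; 12: 0.0332; 18: 0.0419; 24: 0.0476; 30: 0.0501; 36: 0.0508

(standard deviation of a reading: 6 × 10⁻⁴ M)

- Overall: starting material + coupling partner -> product.
- Constant volume, constant temperature.
- "The second partner" is coupling partner.
- An order is taken over about fifteen percent of the charge, up and down.

* order of the initial rate in [starting material], near the charge of the epsilon run, the rate being that where two percent of its starting material are product (one fixed amount of product, the same in the runs compared)
* order of the initial rate in [coupling partner], near the charge of the epsilon run, the rate being that where two percent of its starting material are product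
* product in the zeta run at 90 min, as a share of the starting material charged

Two extreme flasks can be solved in the head. In the first, nothing fades: each 18 min window gains what the first one gained in the epsilon run, 31.8% of the charge. The starting material is then used up by 56.7 min, which comes before 90 min, and the share is 100%. In the second, the reaction stops at the last reading, and the share stays at 37.5%.

I expect the zeta flask to lie between them. The second window of the epsilon run gained 5.75% of the charge by the readings, less than the first, but that gain is not zero.

So I follow the fraction left and not the fraction made. I take the carry ratio, the gain of one window over the gain of the window before it, as the fraction of the yield still to come that survives each window. I assume it stays constant. In the epsilon run it reads 0.181, and the scatter moves it by about 0.0334. The final share of that charge is then the first gain over one minus the ratio, 38.8%. At 90 min in the zeta flask, 0.0194% of that is still to come, so I commit to 38.8%.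

The forecast gives an order of 0.6 in starting material, 0.55 in coupling partner and a share of 38.5%: “Zeta should sit on the plateau, about 0.031 M, or about 38–39%.” My share stands slightly higher.

The flask gives 38.9% for the zeta run, with orders of 0.74 in starting material and 0.51 in coupling partner. The forecast's order in starting material is lower than that.

    starting material + coupling partner ⇌ intermediate, settled at all times (91.90 /M)
    starting material + coupling partner → product (5.052 /M/min)
    2 coupling partner → lost reagent (6.360 /M/min)
    starting material → decomposed substrate (0.08280 /min)

A power law fitted to the runs leaves a root mean square residual of 6.6 in units of the scatter. The carry ratio puts the epsilon run at a quarter of its charge by 10.9 min, and the flask reaches it at 10.5 min. In the delta run the ratio reads 0.232 and the final share 29.5%, which puts that quarter at 23.3 min, and the flask has it at 23.2 min.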